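A direct plan would build the chain in two directions from the C2-symmetric (2R,4R)-1,2:4,5-diepoxypentane A1. The benzylic Grignard reagent A2 would open both oxiranes at their terminal carbons under copper catalysis to give the anti-diol A3, which would then be mono-acetylated and deprotected. Its weakest steps would be three.
- Formation of the electron-rich benzylic Grignard reagent A2: Wurtz homocoupling would compete and an excess would be needed.
- Preparation and isolation of A1: this small, volatile, water-soluble bis-epoxide would cost an asymmetric high-pressure hydrogenation and a double ring closure only to carry two carbinol centres.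
- The separate mono-acetylation of A3: it would add a step without adding complexity.

The target is read as the Tishchenko adduct of a β-hydroxy ketone and acetaldehyde. The route rests on the C3–H and acetyl C–O5 bonds (numbering of hydroxy ketone 10). A samarium-catalysed Evans–Tishchenko reaction turns (5S)-hydroxy ketone 10 into the anti-1,3-diol monoacetate in one operation: it sets C3 from C5 and places exactly one acetate. The feature exploited is the 1,3-anti C–OH/C–OAc array of the heptane chain. Only one stereocentre then comes from a reagent, and it is made with the C4–C5 bond by a catalytic asymmetric Mukaiyama aldol of two guaiacyl building blocks. No benzylic organometallic, no bis-epoxide and no separate acetylation occur.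

Key step: step 6

Assumption: the (S)-tryptophan-derived oxazaborolidinone of step 5 is taken to expose the Re face of aldehyde 8, as recalled for simple aldehydes. Should the opposite sense be found, the catalyst from (R)-tryptophan would be used.

Step 1
Reactants: 1 4-(4-hydroxy-3-methoxyphenyl)butan-2-one (zingerone, commercial)
Product: 2 4-[4-(tert-butyldimethylsilyloxy)-3-methoxyphenyl]butan-2-one
Conditions: TBSCl (1.2 equiv), imidazole (2.5 equiv), DMF, rt
Reagents that add atoms: tert-butyldimethylsilyl chloride, CC(C)(C)[Si](C)(C)Cl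
Why: Imidazole-promoted O-silylation of the phenol removes the only acidic proton before the enolate chemistry and leaves the ketone untouched.

Step 2
Reactants: 2 4-[4-(tert-butyldimethylsilyloxy)-3-methoxyphenyl]butan-2-one
Product: 4 tert-butyl{2-methoxy-4-[3-(trimethylsilyloxy)but-3-en-1-yl]phenoxy}dimethylsilane, via lithium enolate 3 (not isolated)
Conditions: LiN(iPr)2 (1.1 equiv), THF, −78 °C, slow addition of 2; Me3SiCl (1.3 equiv), Et3N, −78 → 0 °C; pentane, filtration, short-path distillation
Reagents that add atoms: chlorotrimethylsilane, C[Si](C)(C)Cl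
Why: Kinetic deprotonation of a methyl ketone by the hindered amide at low temperature should take a proton of the methyl group, and O-silylation of enolate 3 fixes the terminal enol silyl ether (silyl enol ether formation) without creating a stereocentre.

Step 3
Reactants: 5 ethyl 3-(4-hydroxy-3-methoxyphenyl)propanoate (ethyl dihydroferulate, commercial)
Product: 6 ethyl 3-[4-(tert-butyldimethylsilyloxy)-3-methoxyphenyl]propanoate
Conditions: TBSCl (1.2 equiv), imidazole (2.5 equiv), DMF, rt
Reagents that add atoms: tert-butyldimethylsilyl chloride, CC(C)(C)[Si](C)(C)Cl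
Why: The same phenol O-silylation gives the second ring the same protecting group, so that one reagent can free both phenols at the end.

Step 4
Reactants: 6 ethyl 3-[4-(tert-butyldimethylsilyloxy)-3-methoxyphenyl]propanoate
Product: 8 3-[4-(tert-butyldimethylsilyloxy)-3-methoxyphenyl]propanal, via aluminium hemiacetal 7 (not isolated)
Conditions: iBu2AlH (1.05 equiv), CH2Cl2, −78 °C; MeOH, then aq. potassium sodium tartrate
Reagents that add atoms: none
Why: Partial reduction of an ester with diisobutylaluminium hydride, in which the tetrahedral aluminium hemiacetal 7 should persist at −78 °C and release the aldehyde only on aqueous work-up, while the aryl silyl ether is inert to the hydride.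

Step 5
Reactants: 4 tert-butyl{2-methoxy-4-[3-(trimethylsilyloxy)but-3-en-1-yl]phenoxy}dimethylsilane (1.5 equiv); 8 3-[4-(tert-butyldimethylsilyloxy)-3-methoxyphenyl]propanal
Product: 10 (5S)-1,7-bis[4-(tert-butyldimethylsilyloxy)-3-methoxyphenyl]-5-hydroxyheptan-3-one, via silylated aldol adduct 9 (not isolated)
Conditions: B-butyl-1,3,2-oxazaborolidin-5-one from N-tosyl-(S)-tryptophan and BuB(OH)2 (20 mol%), EtCN, −78 °C; then 1 M HCl, THF, 0 °C, brief
Reagents that add atoms: none
Why: Catalytic enantioselective Mukaiyama aldol addition, in which the chiral boron Lewis acid binds the aldehyde oxygen, its indole ring shields one face, the enol silyl ether adds through an open transition state to the Re face to form the C4–C5 bond and set C5 as (S), and the O–SiMe3 bond of adduct 9 is cleaved by the cold dilute acid while the aryl silyl ethers remain.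

Step 6
Reactants: 10 (5S)-1,7-bis[4-(tert-butyldimethylsilyloxy)-3-methoxyphenyl]-5-hydroxyheptan-3-one
Product: 12 (3S,5S)-1,7-bis[4-(tert-butyldimethylsilyloxy)-3-methoxyphenyl]-5-hydroxyheptan-3-yl acetate, via samarium-bound hemiacetal 11 (not isolated)
Conditions: MeCHO (8 equiv, freshly distilled), SmI2 (0.3 equiv, 0.1 M in THF), THF, −10 °C, argon, dark; sat. aq NaHCO3
Reagents that add atoms: acetaldehyde, CC=O
Why: Evans–Tishchenko reduction: trivalent samarium, formed in the flask from SmI2 and acetaldehyde, binds the C5 hydroxyl and the C3 carbonyl of 10 (numbering of 10), the hydroxyl adds to acetaldehyde, and the samarium hemiacetal alkoxide 11 hands its C–H hydride to C3 through a six-membered chair-like transition state held in a bicyclic chelate, so that the hemiacetal carbon becomes the acetyl carbonyl on O5. The closest known reaction type is this very samarium-catalysed intramolecular Tishchenko reduction of β-hydroxy ketones, which is established with acetaldehyde and with chains that lack α-substituents. No ring is closed in the product; the six-membered array exists only in the transition state. The new C3 centre is controlled by C5 alone: with the C6 chain equatorial the hydride reaches only one carbonyl face, which gives the 1,3-anti (3S,5S) relationship. The step needs the internal hydride shift to outrun retro-aldol cleavage and dehydration of 10 and the self-Tishchenko reaction of acetaldehyde, which the chelated intramolecular path, the excess of aldehyde and the low temperature should secure. A later 1,3-acetyl shift would be degenerate because the parent anti-diol is C2-symmetric, so a single monoacetate, the one of the target, can result.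

Step 7
Reactants: 12 (3S,5S)-1,7-bis[4-(tert-butyldimethylsilyloxy)-3-methoxyphenyl]-5-hydroxyheptan-3-yl acetate
Product: 13 (3S,5S)-5-hydroxy-1,7-bis(4-hydroxy-3-methoxyphenyl)heptan-3-yl acetate (target)
Conditions: Bu4NF (2.4 equiv), AcOH (2.6 equiv), THF, 0 °C
Reagents that add atoms: none
Why: Fluoride-induced cleavage of the two aryl silyl ethers (desilylation with a phenoxide leaving group) under acetic acid buffering should leave the secondary acetate and both stereocentres untouched.

**Compound list**
1 | 4-(4-hydroxy-3-methoxyphenyl)butan-2-one (zingerone) | COc1cc(CCC(C)=O)ccc1O | starting material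
2 | 4-[4-(tert-butyldimethylsilyloxy)-3-methoxyphenyl]butan-2-one | COc1cc(CCC(C)=O)ccc1O[Si](C)(C)C(C)(C)C | intermediate
3 | lithium 4-[4-(tert-butyldimethylsilyloxy)-3-methoxyphenyl]but-1-en-2-olate | [Li]OC(=C)CCc1ccc(O[Si](C)(C)C(C)(C)C)c(OC)c1 | intermediate (not isolated)
4 | tert-butyl{2-methoxy-4-[3-(trimethylsilyloxy)but-3-en-1-yl]phenoxy}dimethylsilane | COc1cc(CCC(=C)O[Si](C)(C)C)ccc1O[Si](C)(C)C(C)(C)C | intermediate
5 | ethyl 3-(4-hydroxy-3-methoxyphenyl)propanoate | CCOC(=O)CCc1ccc(O)c(OC)c1 | starting material
6 | ethyl 3-[4-(tert-butyldimethylsilyloxy)-3-methoxyphenyl]propanoate | CCOC(=O)CCc1ccc(O[Si](C)(C)C(C)(C)C)c(OC)c1 | intermediate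
7 | {3-[4-(tert-butyldimethylsilyloxy)-3-methoxyphenyl]-1-ethoxypropoxy}diisobutylaluminium | CCOC(CCc1ccc(O[Si](C)(C)C(C)(C)C)c(OC)c1)O[Al](CC(C)C)CC(C)C | intermediate (not isolated)
8 | 3-[4-(tert-butyldimethylsilyloxy)-3-methoxyphenyl]propanal | O=CCCc1ccc(O[Si](C)(C)C(C)(C)C)c(OC)c1 | intermediate
9 | (5S)-1,7-bis[4-(tert-butyldimethylsilyloxy)-3-methoxyphenyl]-5-(trimethylsilyloxy)heptan-3-one | COc1cc(CC[C@H](O[Si](C)(C)C)CC(=O)CCc2ccc(O[Si](C)(C)C(C)(C)C)c(OC)c2)ccc1O[Si](C)(C)C(C)(C)C | intermediate (not isolated)
10 | (5S)-1,7-bis[4-(tert-butyldimethylsilyloxy)-3-methoxyphenyl]-5-hydroxyheptan-3-one | COc1cc(CC[C@H](O)CC(=O)CCc2ccc(O[Si](C)(C)C(C)(C)C)c(OC)c2)ccc1O[Si](C)(C)C(C)(C)C | intermediate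
11 | (5S)-1,7-bis[4-(tert-butyldimethylsilyloxy)-3-methoxyphenyl]-5-[1-(diiodosamariooxy)ethoxy]heptan-3-one | COc1cc(CC[C@H](OC(C)O[Sm](I)I)CC(=O)CCc2ccc(O[Si](C)(C)C(C)(C)C)c(OC)c2)ccc1O[Si](C)(C)C(C)(C)C | intermediate (not isolated)
12 | (3S,5S)-1,7-bis[4-(tert-butyldimethylsilyloxy)-3-methoxyphenyl]-5-hydroxyheptan-3-yl acetate | COc1cc(CC[C@H](OC(C)=O)C[C@@H](O)CCc2ccc(O[Si](C)(C)C(C)(C)C)c(OC)c2)ccc1O[Si](C)(C)C(C)(C)C | intermediate
13 | (3S,5S)-5-hydroxy-1,7-bis(4-hydroxy-3-methoxyphenyl)heptan-3-yl acetate | COc1cc(CC[C@H](O)C[C@H](CCc2ccc(O)c(OC)c2)OC(C)=O)ccc1O | target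

Total step count: 7. Longest linear sequence: 5 steps (steps 1, 2, 5, 6, 7 or steps 3, 4, 5, 6, 7).

Steps most likely to fail:

Step 5. Poor facial selectivity in the aldol addition, or slow catalyst turnover that lets the enolisable aldehyde condense with itself, would lower the enantiomeric purity of 10. The fallback introduces the C5 oxygen after the carbon–carbon bond, not with it. It sets out from ketone 2 and aldehyde 8: lithium enolate 3 (LiN(iPr)2, THF, −78 °C) would add to 8 to give the racemic β-hydroxy ketone F1. Acid-catalysed dehydration (TsOH, toluene, warm) would give the (E)-enone F2. Enantioselective conjugate borylation (B2pin2, CuCl, NaOtBu, a Josiphos-type ferrocenyl diphosphine of the enantiomer that gives the (S) sense, MeOH, THF) would give the (5S)-β-boryl ketone F3. Its oxidation with NaBO3·4H2O, which proceeds with retention at carbon, would come back to the route at 10.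

Step 6. Sluggish hydride transfer would let retro-aldol cleavage or dehydration of the hydroxy ketone, or consumption of the catalyst by acetaldehyde self-condensation, take over. The fallback separates reduction and acylation. It sets out from 10: hydroxyl-directed anti reduction with Me4NBH(OAc)3 (MeCN/AcOH, −30 °C, internal hydride delivery from the alkoxyborohydride) would give the (3S,5S)-anti-diol F4. Orthoester exchange (MeC(OMe)3, pyridinium tosylate, CH2Cl2) would give the cyclic orthoacetate F5. Its hydrolysis with water can open only to a hydroxy acetate and would come back to the route at 12.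

Step 4. Collapse of the aluminium hemiacetal before the quench would cause over-reduction to the alcohol and give mixtures. The fallback passes through the alcohol on purpose. It sets out from 6: exhaustive reduction (iBu2AlH, 2.5 equiv, CH2Cl2, −78 → 0 °C) would give the primary alcohol F6. Dess–Martin oxidation (NaHCO3, CH2Cl2, rt) would come back to the route at 8.

**Further compounds**
F1 | step 5 | rac-1,7-bis[4-(tert-butyldimethylsilyloxy)-3-methoxyphenyl]-5-hydroxyheptan-3-one | COc1cc(CCC(O)CC(=O)CCc2ccc(O[Si](C)(C)C(C)(C)C)c(OC)c2)ccc1O[Si](C)(C)C(C)(C)C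
F2 | step 5 | (4E)-1,7-bis[4-(tert-butyldimethylsilyloxy)-3-methoxyphenyl]hept-4-en-3-one | COc1cc(CC/C=C/C(=O)CCc2ccc(O[Si](C)(C)C(C)(C)C)c(OC)c2)ccc1O[Si](C)(C)C(C)(C)C
F3 | step 5 | (5S)-1,7-bis[4-(tert-butyldimethylsilyloxy)-3-methoxyphenyl]-5-(4,4,5,5-tetramethyl-1,3,2-dioxaborolan-2-yl)heptan-3-one | COc1cc(CC[C@H](B3OC(C)(C)C(C)(C)O3)CC(=O)CCc2ccc(O[Si](C)(C)C(C)(C)C)c(OC)c2)ccc1O[Si](C)(C)C(C)(C)C
F4 | step 6 | (3S,5S)-1,7-bis[4-(tert-butyldimethylsilyloxy)-3-methoxyphenyl]heptane-3,5-diol | COc1cc(CC[C@H](O)C[C@@H](O)CCc2ccc(O[Si](C)(C)C(C)(C)C)c(OC)c2)ccc1O[Si](C)(C)C(C)(C)C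
F5 | step 6 | (4S,6S)-4,6-bis{2-[4-(tert-butyldimethylsilyloxy)-3-methoxyphenyl]ethyl}-2-methoxy-2-methyl-1,3-dioxane | COc1cc(CC[C@H]2C[C@H](CCc3ccc(O[Si](C)(C)C(C)(C)C)c(OC)c3)OC(C)(OC)O2)ccc1O[Si](C)(C)C(C)(C)C
F6 | step 4 | 3-[4-(tert-butyldimethylsilyloxy)-3-methoxyphenyl]propan-1-ol | OCCCc1ccc(O[Si](C)(C)C(C)(C)C)c(OC)c1
A1 | direct plan | (2R,4R)-1,2:4,5-diepoxypentane | C1O[C@@H]1C[C@@H]1CO1
A2 | direct plan | [4-(benzyloxy)-3-methoxybenzyl]magnesium chloride | COc1cc(C[Mg]Cl)ccc1OCc1ccccc1
A3 | direct plan | (3S,5S)-1,7-bis[4-(benzyloxy)-3-methoxyphenyl]heptane-3,5-diol | COc1cc(CC[C@H](O)C[C@@H](O)CCc2ccc(OCc3ccccc3)c(OC)c2)ccc1OCc1ccccc1
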